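## The problem

Target 20 is a 2,3-trans-dihydroflavonol 3-methyl ether. A chroman-4-one (ring C) is fused to ring A (OH at C5, OMe at C6 and C7, H at C8) and carries a 2,5-dihydroxy-4-methoxyphenyl ring B at C2. Ring C is held together by the O1–C2 aryl ether bond, the C4–C4a aryl ketone bond and the C2–C3–C4 chain. There are two adjacent stereocentres, C2 (R, benzylic ether) and C3 (R, methoxy), trans to each other. C2 is the anchor: once it is fixed, the C3 oxygen can be delivered to the face of ring C away from the aryl group, whereas C3 offers no comparable handle on C2. The finished chromanone is fragile. Base enolises C3/C4, which epimerises C3 and opens ring C by β-elimination of the O1 phenoxide (scrambling C2). Ring B is a hydroquinone that oxidises readily. Of the three ring A oxygens, only O5 can be told apart, through its peri relation to the C4 carbonyl. The enabling feature is that C2 is a secondary carbon benzylic to ring B, bound to the ring A oxygen O1 and attached to C3. With C3=C4 as an alkene, C2 is the branched terminus of a ring B cinnamyl system, and C3=C4 is the metathesis product of a vinyl group on C2 and one on C4a.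

## Retrosynthesis

**20 ⇒ 19.** The last cut is at three O–C bonds: the two benzyl ethers on ring B and the methyl ether at C5. Keeping the hydroquinone masked to the end protects it from the phenoxide chemistry, OsO4 and DDQ used earlier. The forward step must cleave two benzyl ethers and exactly one of five methyl ethers; the C4 carbonyl of 19 marks O5 by chelation.

**19 ⇒ 18.** The O–CH3 bond at C3 is cut. The methyl group cannot come in earlier, because the C3 oxygen enters the molecule as a hydroxyl. The forward step must alkylate a hindered secondary alcohol next to an enolisable ketone without ever forming the enolate.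

**18 ⇒ 17 ⇒ 16.** The C4 carbonyl is traced to a benzylic carbinol, and both C–O bonds at C3 and C4 are cut back to the C3=C4 alkene of 2H-chromene 16. An epoxide opening would place the nucleophile at benzylic C4, not C3, and an enolate oxidation would need the base-labile chromanone first. Chromene 16 has one stereocentre and no ring C oxygen other than O1. The forward steps must add two oxygens syn and anti to the C2 aryl group (diol 17), then oxidise only C4.

**16 ⇒ 15.** The C3=C4 bond is cut by ring-closing metathesis, revealing diene 15 with a vinyl group on C2 and one on C4a. This turns the cyclic problem into an acyclic aryl allyl ether with a single stereocentre. The forward reaction needs only a neutral ruthenium carbene, which cannot disturb C2.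

**15 ⇒ 14 (from 13) + 9.** The O1–C2 bond is cut between ring A phenoxide 14 (the lithium salt of vinylphenol 13) and ring B cinnamyl carbonate 9. Cutting C2–C1' or C2–C3 instead would leave an unsymmetrical heterocycle to build first. An SN2 or Mitsunobu etherification at this carbon would racemise through the stabilised benzylic cation. Iridium catalysis turns that cationic character into an asset: the phenoxide must attack the aryl-bearing allyl terminus, at oxygen, on one face. The cut is convergent, joining two fragments of similar size.

**9 ⇒ 8 ⇒ 7 ⇒ 4 + 5; 4 ⇒ 2 ⇒ 1.** The carbonate comes from cinnamyl alcohol 8, the alcohol from cinnamate 7, and the C=C bond of 7 from aldehyde 4 and triethyl phosphonoacetate 5 (through its sodium salt 6). The formyl group of 4 is cut back to 1,4-bis(benzyloxy)-2-methoxybenzene 2 (through iminium salt 3), whose substitution pattern directs formylation to the one required position. Ether 2 is the dibenzyl ether of 2-methoxyhydroquinone 1.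

**13 ⇒ 12 ⇒ 10.** The vinyl group comes from salicylaldehyde 12 by methylenation, and the formyl group from ortho-formylation of 3,4,5-trimethoxyphenol 10 (through hydroxymethylphenol 11). The two ortho positions of 10 are equivalent, so no regiochemical question arises.

## Roads not taken

**Alternative 1:** Ring A would be built last. The C6 stannane of dihydropyranone A2 (already carrying C2, C3 and ring B) would undergo Stille coupling with the squarate-derived chlorocyclobutenone A3. Thermal ring opening of the resulting 4-alkenylcyclobutenone to a dienylketene and 6π closure would give A1, the 5-hydroxy compound.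
- Merit: the C5 phenol emerges already differentiated from the C6 and C7 methyl ethers, so only debenzylation would remain. In this respect it is better than the chosen plan, which needs a chelation-controlled demethylation.
- Weak points: ring A is available intact as phenol 10, so building it de novo is poor step economy. A2 needs its own asymmetric synthesis of both stereocentres plus a vinyl stannylation. The thermolysis heats a β-aryloxy ketone with an epimerisable C3.
- Comparison: the chosen plan sets against the one advantage a single, well-understood BCl3 step and a convergent union of two cheap aromatic fragments.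

**Alternative 2:** The C3–O bond would be made on a preformed chromanone. Flavanone A6 would be converted into silyl enol ether A5, and dimethyldioxirane would epoxidise C3=C4 anti to the aryl group to give hydroxy ketone A4 after collapse (a Rubottom oxidation).
- Merit: C4 is a ketone from the start, so no diol has to be differentiated. This is a real advantage over steps 10 and 11 of the chosen plan.
- Weak points: A4 is the same compound as 18, so the delicate O-methylation and the deprotection are shared. The problem of C2 is moved, not solved: A6 must be obtained enantioenriched, and forming A5 requires enolising a ketone whose enolate can expel the O1 phenoxide and racemise C2.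
- Comparison: the chosen plan sets C2 by a catalyst in the fragment union, and its intermediates 15, 16 and 17 have no carbonyl through which C2 could be lost.

**Alternative 3:** Ring C would be closed by forming C2–C3. The rhodium carbene from α-diazoketone A7 would insert into the benzylic C–H bond of the O1 benzyl ether to give flavanone A6.
- Merit: A7 is assembled by simple alkylation and acylation chemistry, and one C–C bond formation closes the ring and sets C2.
- Weak points: the carbene sits next to the ether oxygen. Attack on the O1 lone pair followed by a 1,2-benzyl shift (ring contraction), and addition to the electron-rich aryl rings, compete with the six-membered insertion. Enantiocontrol in such insertions is usually moderate. The product has no C3 oxygen, so the step of Alternative 2 and its racemisation risk would still follow.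
- Comparison: it is at least two steps longer to the same hydroxy ketone (A4, identical with 18) and less secure at C2.

Key step: step 8

**Assumptions and remarks on the chemistry**
- The target SMILES encodes (2R,3R), the 2,3-trans isomer; that is what is made.
- L* is the phosphoramidite from (S)-1,1'-bi-2-naphthol and bis[(S)-1-(2-methoxyphenyl)ethyl]amine. By the usual model for aryl-substituted allyl carbonates this (Sa,S,S) ligand should give the (S) ether 15. The sense must be confirmed on the first batch; if it is opposite, the (Ra,R,R) ligand is used with nothing else changed.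
- The C2 descriptor changes from S (15, 16) to R (17 onwards) only because the CIP rank of C3 rises when it gains oxygen; the spatial arrangement at C2 is unchanged.

## Route

Step 1
Reactants: 1 2-methoxybenzene-1,4-diol (2-methoxyhydroquinone)
Product: 2 1,4-bis(benzyloxy)-2-methoxybenzene
Conditions: BnBr (2.4 equiv), K2CO3, DMF, N2, rt → 50 °C
Reagents that add atoms: benzyl bromide, BrCc1ccccc1
Why: Williamson etherification of both phenols; carbonate base under nitrogen keeps the air-sensitive hydroquinone from oxidising before it is capped.

Step 2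
Reactants: 2 1,4-bis(benzyloxy)-2-methoxybenzene
Product: 4 2,5-bis(benzyloxy)-4-methoxybenzaldehyde, via aryl iminium chloride 3 (not isolated)
Conditions: POCl3, DMF, 0 → 60 °C; then ice-water, rt
Reagents that add atoms: N,N-dimethylformamide, CN(C)C=O; water, O
Why: Vilsmeier–Haack formylation; the position para to the methoxy group and ortho to a benzyloxy group is the most activated and least hindered, as with 1,2,4-trialkoxybenzenes, and iminium salt 3 is hydrolysed on work-up.

Step 3
Reactants: 4 2,5-bis(benzyloxy)-4-methoxybenzaldehyde; 5 triethyl phosphonoacetate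
Product: 7 ethyl (E)-3-[2,5-bis(benzyloxy)-4-methoxyphenyl]prop-2-enoate, via sodium phosphonate carbanion 6 (not isolated)
Conditions: 5, NaH, THF, 0 °C; then 4, 0 °C → rt
Reagents that add atoms: none
Why: Horner–Wadsworth–Emmons olefination of an aromatic aldehyde with the stabilised anion 6; reversible addition and syn-elimination should give the (E)-cinnamate.

Step 4
Reactants: 7 ethyl (E)-3-[2,5-bis(benzyloxy)-4-methoxyphenyl]prop-2-enoate
Product: 8 (E)-3-[2,5-bis(benzyloxy)-4-methoxyphenyl]prop-2-en-1-ol
Conditions: i-Bu2AlH (2.5 equiv), CH2Cl2, −78 → 0 °C; then aq. KNaC4H4O6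
Reagents that add atoms: none
Why: 1,2-reduction of a conjugated ester by i-Bu2AlH at low temperature gives the allylic alcohol and leaves the alkene and benzyl ethers alone.

Step 5
Reactants: 8 (E)-3-[2,5-bis(benzyloxy)-4-methoxyphenyl]prop-2-en-1-ol
Product: 9 (E)-3-[2,5-bis(benzyloxy)-4-methoxyphenyl]allyl methyl carbonate
Conditions: ClCO2Me, pyridine, CH2Cl2, 0 °C
Reagents that add atoms: methyl chloroformate, COC(=O)Cl
Why: Acylation of a primary allylic alcohol with a chloroformate; the medium stays basic because the electron-rich cinnamyl system ionises in acid.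

Step 6
Reactants: 10 3,4,5-trimethoxyphenol
Product: 12 6-hydroxy-2,3,4-trimethoxybenzaldehyde, via 2-(hydroxymethyl)-3,4,5-trimethoxyphenol 11 (not isolated)
Conditions: MgCl2, Et3N, (CH2O)n, MeCN, reflux; then 1 M HCl
Reagents that add atoms: paraformaldehyde (as formaldehyde), C=O
Why: Magnesium-mediated ortho-formylation of a phenol: the magnesium phenoxide adds formaldehyde at the ortho carbon to give 11, which is oxidised in place by hydride transfer to a second formaldehyde; the two ortho positions of 10 are equivalent.

Step 7
Reactants: 12 6-hydroxy-2,3,4-trimethoxybenzaldehyde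
Product: 13 3,4,5-trimethoxy-2-vinylphenol
Conditions: Ph3PCH3Br (2.5 equiv), KOt-Bu (3.5 equiv), THF, 0 °C → rt
Reagents that add atoms: methyltriphenylphosphonium bromide, C[P+](c1ccccc1)(c1ccccc1)c1ccccc1.[Br-]
Why: Wittig methylenation of a salicylaldehyde with excess unstabilised ylide; the extra base holds the phenol as its phenoxide, which slows but should not prevent addition to the aldehyde.

Step 8
Reactants: 13 3,4,5-trimethoxy-2-vinylphenol; 9 (E)-3-[2,5-bis(benzyloxy)-4-methoxyphenyl]allyl methyl carbonate
Product: 15 (S)-1-{[1-(2,5-bis(benzyloxy)-4-methoxyphenyl)prop-2-en-1-yl]oxy}-3,4,5-trimethoxy-2-vinylbenzene, via lithium 3,4,5-trimethoxy-2-vinylphenoxide 14 (not isolated)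
Conditions: 13 (1.5 equiv), n-BuLi, THF, 0 °C; then 9, [Ir(cod)Cl]2 (2 mol%), L* (4 mol%; preactivated with n-PrNH2, 50 °C, volatiles removed), THF, rt; then H2O
Reagents that add atoms: none
Why: [Ir(cod)Cl]2 and L* form, after amine-induced C–H activation at a ligand methyl group, a cyclometalated monovalent iridium complex that ionises carbonate 9 to a trivalent iridium π-allyl complex, the methyl carbonate leaving as methoxide and CO2. Phenoxide 14 then attacks from outside the metal, anti to iridium, at the aryl-bearing allyl terminus, forming O1–C2 and returning monovalent iridium. The closest known reaction type is exactly this one: iridium–phosphoramidite allylic etherification of cinnamyl carbonates with alkali-metal aryloxides, ortho-substituted ones included, to branched aryl allyl ethers. No ring is closed here; two fragments are joined and ring C is closed in step 9. The C2 configuration is controlled by the ligand alone, whose binaphthyl and arylethyl groups expose one face of the allyl terminus; neither reactant has a stereocentre. The step needs branched over linear attack, O- over C-alkylation of the phenoxide, and one enantioface. The electron-rich ring B aryl group concentrates positive charge at the benzylic terminus, the lithium counter-ion in THF favours attack through oxygen, and the 2-methoxyphenyl ligand variant is chosen because ortho-substituted cinnamyl carbonates respond better to it. The reaction is stopped at full conversion of 9 at the lowest workable temperature, because the electron-rich branched ether can re-ionise on the catalyst and lose both selectivities.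

Step 9
Reactants: 15 (S)-1-{[1-(2,5-bis(benzyloxy)-4-methoxyphenyl)prop-2-en-1-yl]oxy}-3,4,5-trimethoxy-2-vinylbenzene
Product: 16 (S)-2-[2,5-bis(benzyloxy)-4-methoxyphenyl]-5,6,7-trimethoxy-2H-chromene
Conditions: second-generation Grubbs catalyst (H2IMes)(PCy3)Cl2Ru=CHPh (5 mol%), CH2Cl2, 40 °C
Reagents that add atoms: none
Why: Ring-closing olefin metathesis of the allylic vinyl and styrenyl alkenes closes the six-membered pyran ring at C3=C4 with loss of ethylene; the catalyst loads on the less hindered allylic vinyl group, and the neutral conditions leave the C2 ether stereocentre untouched.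

Step 10
Reactants: 16 (S)-2-[2,5-bis(benzyloxy)-4-methoxyphenyl]-5,6,7-trimethoxy-2H-chromene
Product: 17 (2R,3S,4S)-2-[2,5-bis(benzyloxy)-4-methoxyphenyl]-5,6,7-trimethoxychromane-3,4-diol
Conditions: OsO4 (3 mol%), NMO (1.5 equiv), acetone/H2O, rt
Reagents that add atoms: osmium tetroxide, O=[Os](=O)(=O)=O; N-methylmorpholine N-oxide, C[N+]1([O-])CCOCC1; water, O
Why: Catalytic OsO4 syn-dihydroxylation of the cis-disubstituted styrenyl C3=C4 bond; the C2 aryl group shields its own face of the half-chair 2H-chromene, so both oxygens should arrive anti to it, setting C3 (and, for the moment, C4) relative to C2 as the 2,3-trans-3,4-cis diol.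

Step 11
Reactants: 17 (2R,3S,4S)-2-[2,5-bis(benzyloxy)-4-methoxyphenyl]-5,6,7-trimethoxychromane-3,4-diol
Product: 18 (2R,3R)-2-[2,5-bis(benzyloxy)-4-methoxyphenyl]-3-hydroxy-5,6,7-trimethoxychroman-4-one
Conditions: DDQ (1.3 equiv), CH2Cl2/pH 7 phosphate buffer, 0 °C → rt
Reagents that add atoms: none
Why: DDQ dehydrogenation of an electron-rich benzylic alcohol by hydride abstraction from C4–H, which the ortho and para oxygens of ring A activate while the C3 carbinol has no such activation; the buffer keeps the acidic hydroquinone by-product from ionising the C4 hydroxyl.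

Step 12
Reactants: 18 (2R,3R)-2-[2,5-bis(benzyloxy)-4-methoxyphenyl]-3-hydroxy-5,6,7-trimethoxychroman-4-one
Product: 19 (2R,3R)-2-[2,5-bis(benzyloxy)-4-methoxyphenyl]-3,5,6,7-tetramethoxychroman-4-one
Conditions: Me3OBF4 (3 equiv), 1,8-bis(dimethylamino)naphthalene (3.5 equiv), 4 Å molecular sieves, CH2Cl2, 0 °C → rt
Reagents that add atoms: trimethyloxonium tetrafluoroborate, C[O+](C)C.F[B-](F)(F)F
Why: O-methylation of a secondary alcohol with a trialkyloxonium salt and a non-nucleophilic amine base, conditions that never form the ketone enolate, so C3 should not epimerise and ring C should not open by β-elimination of the O1 phenoxide.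

Step 13
Reactants: 19 (2R,3R)-2-[2,5-bis(benzyloxy)-4-methoxyphenyl]-3,5,6,7-tetramethoxychroman-4-one
Product: 20 (2R,3R)-2-(2,5-dihydroxy-4-methoxyphenyl)-5-hydroxy-3,6,7-trimethoxychroman-4-one
Conditions: BCl3 (8 equiv), C6HMe5 (6 equiv), CH2Cl2, −78 → 0 °C, argon; then H2O
Reagents that add atoms: none
Why: BCl3 cleaves the two aryl benzyl ethers (the benzyl cation is trapped by pentamethylbenzene) and, through a six-membered boron chelate between the C4 carbonyl and O5, only the peri methyl ether; the methyl ethers at C6, C7, C4' and C3 lack this activation at low temperature, and the hydroquinone is freed under argon without base.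

## Compound list

1 | 2-methoxybenzene-1,4-diol (2-methoxyhydroquinone) | COc1cc(O)ccc1O | starting material
2 | 1,4-bis(benzyloxy)-2-methoxybenzene | COc1cc(OCc2ccccc2)ccc1OCc1ccccc1 | intermediate
3 | N-[2,5-bis(benzyloxy)-4-methoxybenzylidene]-N-methylmethanaminium chloride | COc1cc(OCc2ccccc2)c(C=[N+](C)C)cc1OCc1ccccc1.[Cl-] | intermediate
4 | 2,5-bis(benzyloxy)-4-methoxybenzaldehyde | COc1cc(OCc2ccccc2)c(C=O)cc1OCc1ccccc1 | intermediate
5 | triethyl phosphonoacetate | CCOC(=O)CP(=O)(OCC)OCC | starting material
6 | sodium salt of triethyl phosphonoacetate (phosphonate carbanion) | CCOC(=O)[CH-]P(=O)(OCC)OCC.[Na+] | intermediate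
7 | ethyl (E)-3-[2,5-bis(benzyloxy)-4-methoxyphenyl]prop-2-enoate | CCOC(=O)/C=C/c1cc(OCc2ccccc2)c(OC)cc1OCc1ccccc1 | intermediate
8 | (E)-3-[2,5-bis(benzyloxy)-4-methoxyphenyl]prop-2-en-1-ol | OC/C=C/c1cc(OCc2ccccc2)c(OC)cc1OCc1ccccc1 | intermediate
9 | (E)-3-[2,5-bis(benzyloxy)-4-methoxyphenyl]allyl methyl carbonate | COC(=O)OC/C=C/c1cc(OCc2ccccc2)c(OC)cc1OCc1ccccc1 | intermediate
10 | 3,4,5-trimethoxyphenol | COc1cc(O)cc(OC)c1OC | starting material
11 | 2-(hydroxymethyl)-3,4,5-trimethoxyphenol (magnesium-bound in the flask) | OCc1c(O)cc(OC)c(OC)c1OC | intermediate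
12 | 6-hydroxy-2,3,4-trimethoxybenzaldehyde | O=Cc1c(O)cc(OC)c(OC)c1OC | intermediate
13 | 3,4,5-trimethoxy-2-vinylphenol | C=Cc1c(O)cc(OC)c(OC)c1OC | intermediate
14 | lithium 3,4,5-trimethoxy-2-vinylphenoxide | [Li+].C=Cc1c([O-])cc(OC)c(OC)c1OC | intermediate
15 | (S)-1-{[1-(2,5-bis(benzyloxy)-4-methoxyphenyl)prop-2-en-1-yl]oxy}-3,4,5-trimethoxy-2-vinylbenzene | COc1cc(OCc2ccccc2)c(cc1OCc1ccccc1)[C@H](C=C)Oc1cc(OC)c(OC)c(OC)c1C=C | intermediate
16 | (S)-2-[2,5-bis(benzyloxy)-4-methoxyphenyl]-5,6,7-trimethoxy-2H-chromene | COc1cc(OCc2ccccc2)c(cc1OCc1ccccc1)[C@H]1Oc2cc(OC)c(OC)c(OC)c2C=C1 | intermediate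
17 | (2R,3S,4S)-2-[2,5-bis(benzyloxy)-4-methoxyphenyl]-5,6,7-trimethoxychromane-3,4-diol (2,3-trans-3,4-cis) | COc1cc(OCc2ccccc2)c(cc1OCc1ccccc1)[C@H]1Oc2cc(OC)c(OC)c(OC)c2[C@H](O)[C@@H]1O | intermediate
18 | (2R,3R)-2-[2,5-bis(benzyloxy)-4-methoxyphenyl]-3-hydroxy-5,6,7-trimethoxychroman-4-one | COc1cc(OCc2ccccc2)c(cc1OCc1ccccc1)[C@H]1Oc2cc(OC)c(OC)c(OC)c2C(=O)[C@@H]1O | intermediate
19 | (2R,3R)-2-[2,5-bis(benzyloxy)-4-methoxyphenyl]-3,5,6,7-tetramethoxychroman-4-one | COc1cc(OCc2ccccc2)c(cc1OCc1ccccc1)[C@H]1Oc2cc(OC)c(OC)c(OC)c2C(=O)[C@@H]1OC | intermediate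
20 | (2R,3R)-2-(2,5-dihydroxy-4-methoxyphenyl)-5-hydroxy-3,6,7-trimethoxychroman-4-one | COc1cc(O)c([C@H]2Oc3cc(OC)c(OC)c(O)c3C(=O)[C@@H]2OC)cc1O | target

## Step count and risks

Total: 13 steps. Longest linear sequence: 11 steps (steps 1–5 and 8–13); ring A is made in steps 6 and 7.

**Step 8 (key step).**
- Risk: loss of enantio- and regiocontrol through re-ionisation of the electron-rich branched ether on the catalyst, and slow ionisation of the carbonate caused by the ortho benzyloxy group.
- Fallback: the same O1–C2 bond is formed between the same two fragments by iminium-ion organocatalysis, setting out from 8 and 12. Alcohol 8 is oxidised with MnO2 to (E)-3-[2,5-bis(benzyloxy)-4-methoxyphenyl]prop-2-enal F1. F1 and salicylaldehyde 12 undergo the domino oxa-Michael/aldol condensation under a diarylprolinol silyl ether (the antipode that gives the 2R product) with a benzoic acid co-catalyst, giving (R)-2-[2,5-bis(benzyloxy)-4-methoxyphenyl]-5,6,7-trimethoxy-2H-chromene-3-carbaldehyde F2. Stoichiometric RhCl(PPh3)3 (Tsuji–Wilkinson decarbonylation) at the lowest workable temperature removes the formyl group and rejoins the route at 16. This replaces steps 7–9.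

**Step 11.**
- Risk: competing hydride abstraction at the C2–H bond (benzylic to ring B), acid-triggered ionisation of the C4 hydroxyl by the hydroquinone by-product, or glycol cleavage.
- Fallback: no oxidant selectivity is needed. From 17, NaH/MeI in THF gives (2R,3S,4S)-2-[2,5-bis(benzyloxy)-4-methoxyphenyl]-3,4,5,6,7-pentamethoxychromane F3. Dilute HCl in THF/H2O exchanges only the doubly activated benzylic C4 methoxy group for hydroxyl by an SN1 path, giving (2R,3S)-2-[2,5-bis(benzyloxy)-4-methoxyphenyl]-3,5,6,7-tetramethoxychroman-4-ol F4 (both C4 epimers serve). Dess–Martin periodinane with NaHCO3 in CH2Cl2 oxidises F4 to 19, so step 12 is bypassed as well.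

**Step 12.**
- Risk: incomplete alkylation of a hindered, hydrogen-bonded hydroxyl, or enolisation-driven loss of C3 and C2 integrity (epimerisation, ring opening) if any stronger base is needed.
- Fallback: the methyl group is put on before the ketone exists. From 17, bis-methylation gives the pentamethoxychromane F3 (as under step 11). DDQ in wet CH2Cl2 then abstracts hydride from C4–H of the benzylic methyl ether, and the oxocarbenium ion is hydrolysed to ketone 19. This branch makes no compound beyond F3.

**Step 13.**
- Risk: over-demethylation (at C6 after the C5 phenol is freed, or at C3 through a five-membered chelate), Lewis-acid ionisation of the C2–O1 bond, and air oxidation of the freed hydroquinone.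
- Fallback: the two tasks are separated. From 19, hydrogenolysis (H2, Pd/C, EtOAc) gives (2R,3R)-2-(2,5-dihydroxy-4-methoxyphenyl)-3,5,6,7-tetramethoxychroman-4-one F5. The milder chelating Lewis acid MgI2·OEt2 in THF then removes only the C5 methyl group, giving 20.

**Step 7.**
- Risk: slow addition of the ylide to a di-ortho-substituted, phenoxide-deactivated aldehyde, and polymerisation of the electron-rich vinylphenol on isolation.
- Fallback: the order is reversed. From 12, n-BuLi gives lithium 2-formyl-3,4,5-trimethoxyphenoxide F6, which is etherified with 9 under the step 8 conditions to (S)-2-{[1-(2,5-bis(benzyloxy)-4-methoxyphenyl)prop-2-en-1-yl]oxy}-4,5,6-trimethoxybenzaldehyde F7. Wittig methylenation of the now phenol-free aldehyde (Ph3P=CH2, THF) rejoins the route at 15.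

## Further compounds

F1 | step 8 | (E)-3-[2,5-bis(benzyloxy)-4-methoxyphenyl]prop-2-enal | O=C/C=C/c1cc(OCc2ccccc2)c(OC)cc1OCc1ccccc1
F2 | step 8 | (R)-2-[2,5-bis(benzyloxy)-4-methoxyphenyl]-5,6,7-trimethoxy-2H-chromene-3-carbaldehyde | COc1cc(OCc2ccccc2)c(cc1OCc1ccccc1)[C@H]1Oc2cc(OC)c(OC)c(OC)c2C=C1C=O
F3 | step 11 | (2R,3S,4S)-2-[2,5-bis(benzyloxy)-4-methoxyphenyl]-3,4,5,6,7-pentamethoxychromane | COc1cc(OCc2ccccc2)c(cc1OCc1ccccc1)[C@H]1Oc2cc(OC)c(OC)c(OC)c2[C@H](OC)[C@@H]1OC
F4 | step 11 | (2R,3S)-2-[2,5-bis(benzyloxy)-4-methoxyphenyl]-3,5,6,7-tetramethoxychroman-4-ol (C4 epimers) | COc1cc(OCc2ccccc2)c(cc1OCc1ccccc1)[C@H]1Oc2cc(OC)c(OC)c(OC)c2C(O)[C@@H]1OC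
F0 | step 12 | none | none
F5 | step 13 | (2R,3R)-2-(2,5-dihydroxy-4-methoxyphenyl)-3,5,6,7-tetramethoxychroman-4-one | COc1cc(O)c([C@H]2Oc3cc(OC)c(OC)c(OC)c3C(=O)[C@@H]2OC)cc1O
F6 | step 7 | lithium 2-formyl-3,4,5-trimethoxyphenoxide | [Li+].O=Cc1c([O-])cc(OC)c(OC)c1OC
F7 | step 7 | (S)-2-{[1-(2,5-bis(benzyloxy)-4-methoxyphenyl)prop-2-en-1-yl]oxy}-4,5,6-trimethoxybenzaldehyde | COc1cc(OCc2ccccc2)c(cc1OCc1ccccc1)[C@H](C=C)Oc1cc(OC)c(OC)c(OC)c1C=O
A1 | alternative 1 | (2R,3R)-2-[2,5-bis(benzyloxy)-4-methoxyphenyl]-5-hydroxy-3,6,7-trimethoxychroman-4-one | COc1cc(OCc2ccccc2)c(cc1OCc1ccccc1)[C@H]1Oc2cc(OC)c(OC)c(O)c2C(=O)[C@@H]1OC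
A2 | alternative 1 | (2R,3R)-2-[2,5-bis(benzyloxy)-4-methoxyphenyl]-3-methoxy-6-(tributylstannyl)-2,3-dihydro-4H-pyran-4-one | COc1cc(OCc2ccccc2)c(cc1OCc1ccccc1)[C@H]1OC(=CC(=O)[C@@H]1OC)[Sn](CCCC)(CCCC)CCCC
A3 | alternative 1 | 4-chloro-2,3-dimethoxycyclobut-2-en-1-one | COC1=C(OC)C(Cl)C1=O
A4 | alternative 2 | (2R,3R)-2-[2,5-bis(benzyloxy)-4-methoxyphenyl]-3-hydroxy-5,6,7-trimethoxychroman-4-one | COc1cc(OCc2ccccc2)c(cc1OCc1ccccc1)[C@H]1Oc2cc(OC)c(OC)c(OC)c2C(=O)[C@@H]1O
A5 | alternative 2 | (S)-{[2-(2,5-bis(benzyloxy)-4-methoxyphenyl)-5,6,7-trimethoxy-2H-chromen-4-yl]oxy}trimethylsilane | COc1cc(OCc2ccccc2)c(cc1OCc1ccccc1)[C@H]1Oc2cc(OC)c(OC)c(OC)c2C(O[Si](C)(C)C)=C1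
A6 | alternative 3 | (2S)-2-[2,5-bis(benzyloxy)-4-methoxyphenyl]-5,6,7-trimethoxychroman-4-one | COc1cc(OCc2ccccc2)c(cc1OCc1ccccc1)[C@H]1Oc2cc(OC)c(OC)c(OC)c2C(=O)C1
A7 | alternative 3 | 1-{2-[(2,5-bis(benzyloxy)-4-methoxybenzyl)oxy]-4,5,6-trimethoxyphenyl}-2-diazoethan-1-one | COc1cc(OCc2ccccc2)c(cc1OCc1ccccc1)COc1cc(OC)c(OC)c(OC)c1C(=O)C=[N+]=[N-]
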